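All runs stem from a simulated flask for substances that don't exist, noise included.

At the reading time of 8.0 h, the question is how much gas has entered the flask for each mole of starting material charged.

| flask | starting material | gas phase | remark | time |
|---|---|---|---|---|
| eta | 1.1 M | 35 mM (held) | run made earlier |  |
| delta | 1.8 M | 35 mM (held) | run made earlier |  |
| flask | 0.80 M | 35 mM (held) |  | 8.0 h |

| run | time / h | target / % |
|---|---|---|
| eta | 1.33 | 10.0 |
| eta | 3.00 | 14.3 |
| eta | 4.00 | 14.1 |
| eta | 6.00 | 14.4 |
| eta | 8.00 | 12.7 |
| eta | 10.0 | 9.5 |
| delta | 0.833 | 5.3 |
| delta | 1.33 | 5.9 |
| delta | 2.00 | 8.3 |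
| delta | 2.50 | 10.0 |
| delta | 4.00 | 12.1 |
| delta | 6.00 | 13.1 |
| delta | 10.0 | 11.9 |

(scatter of a reading: 0.5 percentage points)
* target at 8.0 h, in percent of the starting material charged
* concentration of dissolved gas in solution at 8.0 h, in percent of saturation
- at the start none of the gas phase is in solution

1. Reacted gas must first dissolve, so target formed counts gas taken up. The first delta reading gives an uptake of at least 0.115 M h⁻¹. Uptake times time over charge is the gas equivalents, 1.15 for the flask.
2. This measure brings the runs together on the rising side: eta and delta both read 10.0% at 0.138 and 0.159 equivalents.
3. From above: the last eta reading, 9.5% at 1.04 equivalents, lies past its peak and below the flask, so target stands under it, within the scatter.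
4. From below: doubling the fall of eta's last step gives 6.30%. However, delta at 10.0 h reads 11.9% and eta at 6.00 h reads 14.4% at nearly equal equivalents, so the longer run stands lower. The flask is shorter than eta's last reading, which favours the straight line through eta's last readings: 7.90%.
5. The forecast gives 9.2%, inside this bracket, and 30% for dissolved gas, “poorly pinned”.
6. The flask gives 9.87% of target and 11.8% of saturation.

    target → over-reaction product (k = 0.00210 min⁻¹)
    starting material + dissolved gas → target (k = 1.00 M⁻¹ min⁻¹)
    gas phase ⇌ dissolved gas, rate k3*(csat - [dissolved gas]) (kL = 0.0630 min⁻¹)
    dissolved gas + target → over-reacted product (k = 3.10 M⁻¹ min⁻¹)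

At 8.00 h, dissolved gas in the flask is made 1.01 times as fast as it is used, a quasi-steady state. Target, over-reacted product and over-reaction product there hold 1.22 equivalents, above the 1.15 counted from the first delta reading. At the same uptake, the neighbour flask with 0.32 M would be offered 2.86 equivalents, more than the two its charge can bind, which points to a flask past its target peak; it holds 0.0662% target and 91.4% over-reacted product, with dissolved gas at 0.0339 M against a saturation value of 35 mM, so its uptake fell short of that offer.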